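**Plan**

1. Carbon labels (daucane numbering): C1 methyl-bearing fusion carbon, C2/C3 ring CH2, C4 isopropyl carbinol carbon, C5 fusion CH, C6 CHOH, C7=C8(CH3), C9 ketone, C10 CH2.
2. Retrosynthetic cuts, in order: C4–O aroyl ester; C7=C8 unsaturation; C8–C9 ring bond; C4–isopropyl bond; C5–C6 bond (aldol); C1–CH3 bond (conjugate addition); cyclopentenone–CH2CO2tBu bond.
3. Enabling feature: in the seven-membered ring the C9 ketone and the C6 oxygen are 1,4-related across C7–C8, so a C9 acyl radical, tied through C10 to C1, can close onto C8, the β-carbon of a C6 propenyl ketone attached to C5 of the cyclopentane.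
4. Forward order: the five-membered ring comes from 3-ethoxycyclopentenone; the arms are attached at C1 (acetate arm, methyl), C5 (four-carbon C6–C8 unit) and C4 (isopropyl); the seven-membered ring closes in step 8; reduction, acylation, dehydrogenation and desilylation follow.
5. Stereochemistry: C1 from the chiral copper catalyst; C5 and then C4 by relay (aldol anti to the acetate arm, isopropyl anti to the C5 arm); C6 by hydride delivery from the C4 hydroxyl; C8 is uncontrolled and erased in step 15.

Key step: step 8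

Remarks: the ligand antipode used in step 2 is the one that, by its accepted facial model, delivers methyl to the Si face of the enone β-carbon (giving C1 R). Daucane-based names use the carbon labels of line 1. Where C6 (compounds 8–11) or C8 (compounds 16–19, 23, 24) is undefined in a SMILES string, both epimers are meant.

**Route**

Step 1
Reactants: 1 3-ethoxycyclopent-2-en-1-one; 2 tert-butyl acetate
Product: 5 tert-butyl 2-(3-oxocyclopent-1-en-1-yl)acetate, via lithium enolate of tert-butyl acetate 3 (not isolated), via lithium alkoxide 1,2-adduct 4 (not isolated)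
Conditions: LiN(iPr)2, THF, −78 °C; then 1, −78 to 0 °C; then 1 M aq. HCl, 23 °C
Reagents that add atoms: water, O
Why: Stork–Danheiser sequence, in which the ester enolate adds 1,2 to the vinylogous ester carbonyl and acid hydrolysis of the enol ether with loss of the tertiary hydroxyl transposes the enone while the tert-butyl ester survives.

Step 2
Reactants: 5 tert-butyl 2-(3-oxocyclopent-1-en-1-yl)acetate; 6 (E)-but-2-enal
Product: 8 tert-butyl 2-[(1R,2S)-2-[(E)-1-hydroxybut-2-en-1-yl]-1-methyl-3-oxocyclopentyl]acetate, via dimethylaluminium enolate 7 (not isolated)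
Conditions: Cu(O2CC4H3S) (CuTC, cat.), chiral ligand Ph2PN[CH(CH3)(2-naphthyl)]2 (cat.), AlMe3, Et2O, −30 °C; then 6, −78 to −30 °C; aq. potassium sodium tartrate
Reagents that add atoms: trimethylaluminium, C[Al](C)C
Why: Copper-catalysed asymmetric conjugate addition of AlMe3 sets the quaternary C1 (R) under ligand control, and the regiodefined aluminium enolate then undergoes an aldol addition at C5 on the face opposite the bulkier CH2CO2tBu arm, so that C6 lies cis to the C1 methyl; the C6 carbinol configuration is left open because C6 is oxidised in step 5.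

Step 3
Reactants: 8 tert-butyl 2-[(1R,2S)-2-[(E)-1-hydroxybut-2-en-1-yl]-1-methyl-3-oxocyclopentyl]acetate
Product: 9 tert-butyl 2-[(1R,2S)-1-methyl-3-oxo-2-[(E)-1-(triethylsilyloxy)but-2-en-1-yl]cyclopentyl]acetate
Conditions: Et3SiCl, imidazole, DMF, 0 to 23 °C
Reagents that add atoms: chlorotriethylsilane, CC[Si](Cl)(CC)CC
Why: Routine silylation of a secondary alcohol blocks retro-aldol cleavage and enlarges the C5 side chain for the facial control needed in step 4.

Step 4
Reactants: 9 tert-butyl 2-[(1R,2S)-1-methyl-3-oxo-2-[(E)-1-(triethylsilyloxy)but-2-en-1-yl]cyclopentyl]acetate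
Product: 11 tert-butyl 2-[(1R,2S,3R)-3-hydroxy-2-[(E)-1-hydroxybut-2-en-1-yl]-1-methyl-3-(propan-2-yl)cyclopentyl]acetate, via TES-protected tertiary alcohol 10 (not isolated)
Conditions: CeCl3, iPrMgCl, THF, −78 °C; aq. NH4Cl; then PPTS, MeOH, 23 °C
Reagents that add atoms: isopropylmagnesium chloride, CC(C)[Mg]Cl
Why: Organocerium 1,2-addition (which suppresses enolisation and β-hydride reduction and spares the tert-butyl ester) should occur on the C4 carbonyl face anti to the bulky C5 side chain, placing the C4 oxygen cis to C6 and to the C1 methyl (4R), and mild acid methanolysis then removes the secondary allylic silyl ether.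

Step 5
Reactants: 11 tert-butyl 2-[(1R,2S,3R)-3-hydroxy-2-[(E)-1-hydroxybut-2-en-1-yl]-1-methyl-3-(propan-2-yl)cyclopentyl]acetate
Product: 12 tert-butyl 2-[(1R,2R,3R)-2-[(E)-but-2-enoyl]-3-hydroxy-1-methyl-3-(propan-2-yl)cyclopentyl]acetate
Conditions: Dess–Martin periodinane, NaHCO3, CH2Cl2, 0 to 23 °C
Reagents that add atoms: none
Why: Dess–Martin oxidation converts both C6 epimers of the secondary allylic alcohol into one (E)-propenyl ketone, while the tertiary C4 alcohol cannot be oxidised and the buffer prevents its dehydration.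

Step 6
Reactants: 12 tert-butyl 2-[(1R,2R,3R)-2-[(E)-but-2-enoyl]-3-hydroxy-1-methyl-3-(propan-2-yl)cyclopentyl]acetate
Product: 14 2-[(1R,2R,3R)-2-[(E)-but-2-enoyl]-1-methyl-3-(propan-2-yl)-3-(triethylsilyloxy)cyclopentyl]acetic acid, via bis-silylated TES ester 13 (not isolated)
Conditions: Et3SiOTf, 2,6-lutidine, CH2Cl2, −78 to 23 °C; then aq. NaH2PO4, THF
Reagents that add atoms: triethylsilyl trifluoromethanesulfonate, CC[Si](CC)(CC)OS(=O)(=O)C(F)(F)F
Why: Silyl triflate with 2,6-lutidine silylates the hindered tertiary alcohol and, by O-silylation of the ester carbonyl and loss of isobutene, performs the known non-protic cleavage of a tert-butyl ester to a silyl ester that hydrolyses on buffered work-up, the weak hindered base being unable to enolise the hindered enone.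

Step 7
Reactants: 14 2-[(1R,2R,3R)-2-[(E)-but-2-enoyl]-1-methyl-3-(propan-2-yl)-3-(triethylsilyloxy)cyclopentyl]acetic acid
Product: 15 Se-phenyl 2-[(1R,2R,3R)-2-[(E)-but-2-enoyl]-1-methyl-3-(propan-2-yl)-3-(triethylsilyloxy)cyclopentyl]ethaneselenoate
Conditions: N-(phenylselanyl)phthalimide, PBu3, THF, −20 to 23 °C
Reagents that add atoms: N-(phenylselanyl)phthalimide, O=C1N([Se]c2ccccc2)C(=O)c2ccccc12
Why: Phosphine-mediated selenoesterification (acyloxyphosphonium formation, then attack of phenylselenolate) gives the acyl selenide with phthalimide instead of free benzeneselenol as by-product, which protects the propenyl ketone from conjugate addition.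

Step 8
Reactants: 15 Se-phenyl 2-[(1R,2R,3R)-2-[(E)-but-2-enoyl]-1-methyl-3-(propan-2-yl)-3-(triethylsilyloxy)cyclopentyl]ethaneselenoate
Product: 16 (1R,4R,5R)-4-(triethylsilyloxy)daucane-6,9-dione
Conditions: Bu3SnH, AIBN (syringe pump, 8 h), benzene (0.005 M), 80 °C
Reagents that add atoms: none
Why: The tributylstannyl radical abstracts the phenylselanyl group to give the C9 acyl radical, which adds to C8, the β-carbon of the propenyl ketone, and the resulting C7 α-keto radical takes hydrogen from Bu3SnH to carry the chain. The closest known reaction type is the tin-hydride-mediated cyclisation of selenoester-derived acyl radicals onto electron-poor alkenes, including endo closures when the acceptor carbonyl lies inside the tether. The seven-membered ring (C1, C5, C6, C7, C8, C9, C10) closes in the 7-endo-trig mode and is trans-fused because the two arms are already trans on the cyclopentane. The new stereocentre C8 has no controlling element and should form as both epimers, which is harmless because C8 becomes sp2 in step 15. The step needs attack at C8 and not at C7 (6-exo), and ring closure faster than hydrogen transfer or CO loss: the nucleophilic acyl radical is polarity-matched with the electrophilic β-carbon and gives a stabilised enoxyl radical, slow stannane addition at high dilution disfavours direct reduction, and a primary-alkyl acyl radical that would expel a neopentyl-type radical decarbonylates slowly.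

Step 9
Reactants: 16 (1R,4R,5R)-4-(triethylsilyloxy)daucane-6,9-dione
Product: 17 (1R,4R,5R)-4-hydroxydaucane-6,9-dione
Conditions: HF·pyridine, pyridine, THF, 0 to 23 °C
Reagents that add atoms: none
Why: Buffered acidic fluoride desilylation frees the tertiary alcohol without the retro-aldol or E1cB loss that a basic fluoride source could cause in this β-hydroxy ketone.

Step 10
Reactants: 17 (1R,4R,5R)-4-hydroxydaucane-6,9-dione
Product: 18 (1R,4R,5S,6S)-4,6-dihydroxydaucan-9-one
Conditions: Me4NBH(OAc)3, MeCN/AcOH, −30 to 0 °C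
Reagents that add atoms: none
Why: Evans–Saksena hydroxyl-directed reduction, in which the C4 hydroxyl exchanges onto boron and delivers hydride through a chair-like six-membered transition state to the C6 carbonyl face on the side of O4 (1,3-anti diol, 6S), while the C9 ketone has no suitably placed hydroxyl and is not touched by the triacetoxyborohydride.

Step 11
Reactants: 18 (1R,4R,5S,6S)-4,6-dihydroxydaucan-9-one
Product: 19 (1R,4R,5S,6S)-6-(tert-butyldimethylsilyloxy)-4-hydroxydaucan-9-one
Conditions: tBuMe2SiOTf (1.05 equiv), 2,6-lutidine, CH2Cl2, −78 °C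
Reagents that add atoms: tert-butyldimethylsilyl trifluoromethanesulfonate, CC(C)(C)[Si](C)(C)OS(=O)(=O)C(F)(F)F
Why: Low-temperature silyl triflate silylation distinguishes the secondary C6 hydroxyl from the far more hindered tertiary C4 hydroxyl, and any transannular C6–O–C9 hemiketal is drained through the open hydroxy ketone.

Step 12
Reactants: 20 4-hydroxybenzoic acid
Product: 21 tert-butyldimethylsilyl 4-(tert-butyldimethylsilyloxy)benzoate
Conditions: tBuMe2SiCl (2.2 equiv), imidazole, DMF, 23 °C
Reagents that add atoms: tert-butyldimethylsilyl chloride, CC(C)(C)[Si](C)(C)Cl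
Why: Exhaustive silylation of a phenol and a carboxylic acid with a silyl chloride and imidazole is routine.

Step 13
Reactants: 21 tert-butyldimethylsilyl 4-(tert-butyldimethylsilyloxy)benzoate
Product: 22 4-(tert-butyldimethylsilyloxy)benzoyl chloride
Conditions: (COCl)2, DMF (cat.), CH2Cl2, 0 to 23 °C; volatiles removed in vacuo
Reagents that add atoms: oxalyl chloride, O=C(Cl)C(Cl)=O
Why: Silyl esters are converted by oxalyl chloride and catalytic DMF (Vilsmeier-type activation) into acid chlorides under neutral conditions, so the aryl silyl ether never meets HCl.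

Step 14
Reactants: 19 (1R,4R,5S,6S)-6-(tert-butyldimethylsilyloxy)-4-hydroxydaucan-9-one; 22 4-(tert-butyldimethylsilyloxy)benzoyl chloride
Product: 24 (1R,4R,5S,6S)-6-(tert-butyldimethylsilyloxy)-9-oxodaucan-4-yl 4-(tert-butyldimethylsilyloxy)benzoate, via lithium C4-alkoxide 23 (not isolated)
Conditions: LiN(SiMe3)2 (1.05 equiv), THF, −78 °C; then 22, −78 to 0 °C
Reagents that add atoms: none
Why: Acylation of a lithium alkoxide with an aroyl chloride is the usual esterification of a hindered tertiary alcohol in polyfunctional ketones; kinetic O–H deprotonation with one equivalent of amide base at −78 °C precedes ketone enolisation, and acylating before the enone exists avoids oxa-Michael addition of the alkoxide to C7.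

Step 15
Reactants: 24 (1R,4R,5S,6S)-6-(tert-butyldimethylsilyloxy)-9-oxodaucan-4-yl 4-(tert-butyldimethylsilyloxy)benzoate
Product: 25 (1R,4R,5S,6S)-6-(tert-butyldimethylsilyloxy)-9-oxodauc-7-en-4-yl 4-(tert-butyldimethylsilyloxy)benzoate
Conditions: 2-iodoxybenzoic acid (IBX), DMSO/fluorobenzene, 70 °C
Reagents that add atoms: none
Why: IBX dehydrogenation of ketones proceeds through the more substituted enol, and since C10 has no β-hydrogen (C1 is quaternary) only the conjugated C7=C8 enone can form, which also merges the two C8 epimers.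

Step 16
Reactants: 25 (1R,4R,5S,6S)-6-(tert-butyldimethylsilyloxy)-9-oxodauc-7-en-4-yl 4-(tert-butyldimethylsilyloxy)benzoate
Product: 26 (1R,4R,5S,6S)-6-hydroxy-9-oxodauc-7-en-4-yl 4-hydroxybenzoate
Conditions: HF·pyridine, pyridine, THF, 0 to 23 °C
Reagents that add atoms: none
Why: Fluoride desilylation under mildly acidic conditions cleaves the aryl and the secondary silyl ether together and avoids the base-promoted 1,3-acyl shift from the tertiary to the secondary oxygen.

**Compound list**

1 | 3-ethoxycyclopent-2-en-1-one | CCOC1=CC(=O)CC1 | starting material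
2 | tert-butyl acetate | CC(=O)OC(C)(C)C | starting material
3 | lithium 1-tert-butoxyethen-1-olate (lithium enolate of 2; not isolated) | C=C(O[Li])OC(C)(C)C | intermediate
4 | lithium 1-(2-tert-butoxy-2-oxoethyl)-3-ethoxycyclopent-2-en-1-olate (racemic 1,2-adduct; not isolated) | CCOC1=CC(O[Li])(CC(=O)OC(C)(C)C)CC1 | intermediate
5 | tert-butyl 2-(3-oxocyclopent-1-en-1-yl)acetate | O=C1C=C(CC(=O)OC(C)(C)C)CC1 | intermediate
6 | (E)-but-2-enal (crotonaldehyde) | C/C=C/C=O | starting material
7 | tert-butyl 2-[(1R)-3-(dimethylalumanyloxy)-1-methylcyclopent-2-en-1-yl]acetate (aluminium enolate; not isolated) | C[Al](C)OC1=C[C@@](C)(CC(=O)OC(C)(C)C)CC1 | intermediate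
8 | tert-butyl 2-[(1R,2S)-2-[(E)-1-hydroxybut-2-en-1-yl]-1-methyl-3-oxocyclopentyl]acetate (C1 R, C5 S; C6 epimers) | C/C=C/C(O)[C@@H]1[C@@](C)(CC(=O)OC(C)(C)C)CCC1=O | intermediate
9 | tert-butyl 2-[(1R,2S)-1-methyl-3-oxo-2-[(E)-1-(triethylsilyloxy)but-2-en-1-yl]cyclopentyl]acetate (C6 epimers) | C/C=C/C(O[Si](CC)(CC)CC)[C@@H]1[C@@](C)(CC(=O)OC(C)(C)C)CCC1=O | intermediate
10 | tert-butyl 2-[(1R,2S,3R)-3-hydroxy-1-methyl-3-(propan-2-yl)-2-[(E)-1-(triethylsilyloxy)but-2-en-1-yl]cyclopentyl]acetate (C6 epimers; not isolated) | C/C=C/C(O[Si](CC)(CC)CC)[C@@H]1[C@@](C)(CC(=O)OC(C)(C)C)CC[C@@]1(O)C(C)C | intermediate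
11 | tert-butyl 2-[(1R,2S,3R)-3-hydroxy-2-[(E)-1-hydroxybut-2-en-1-yl]-1-methyl-3-(propan-2-yl)cyclopentyl]acetate (C1 R, C5 S, C4 R; C6 epimers) | C/C=C/C(O)[C@@H]1[C@@](C)(CC(=O)OC(C)(C)C)CC[C@@]1(O)C(C)C | intermediate
12 | tert-butyl 2-[(1R,2R,3R)-2-[(E)-but-2-enoyl]-3-hydroxy-1-methyl-3-(propan-2-yl)cyclopentyl]acetate | C/C=C/C(=O)[C@@H]1[C@@](C)(CC(=O)OC(C)(C)C)CC[C@@]1(O)C(C)C | intermediate
13 | triethylsilyl 2-[(1R,2R,3R)-2-[(E)-but-2-enoyl]-1-methyl-3-(propan-2-yl)-3-(triethylsilyloxy)cyclopentyl]acetate (not isolated) | C/C=C/C(=O)[C@@H]1[C@@](C)(CC(=O)O[Si](CC)(CC)CC)CC[C@@]1(O[Si](CC)(CC)CC)C(C)C | intermediate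
14 | 2-[(1R,2R,3R)-2-[(E)-but-2-enoyl]-1-methyl-3-(propan-2-yl)-3-(triethylsilyloxy)cyclopentyl]acetic acid | C/C=C/C(=O)[C@@H]1[C@@](C)(CC(=O)O)CC[C@@]1(O[Si](CC)(CC)CC)C(C)C | intermediate
15 | Se-phenyl 2-[(1R,2R,3R)-2-[(E)-but-2-enoyl]-1-methyl-3-(propan-2-yl)-3-(triethylsilyloxy)cyclopentyl]ethaneselenoate (arms at C1 and C5 trans) | C/C=C/C(=O)[C@@H]1[C@@](C)(CC(=O)[Se]c2ccccc2)CC[C@@]1(O[Si](CC)(CC)CC)C(C)C | intermediate
16 | (1R,4R,5R)-4-(triethylsilyloxy)daucane-6,9-dione (trans-fused; C8 epimers) | CC1CC(=O)[C@@H]2[C@](C)(CC[C@@]2(O[Si](CC)(CC)CC)C(C)C)CC1=O | intermediate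
17 | (1R,4R,5R)-4-hydroxydaucane-6,9-dione (C8 epimers) | CC1CC(=O)[C@@H]2[C@](C)(CC[C@@]2(O)C(C)C)CC1=O | intermediate
18 | (1R,4R,5S,6S)-4,6-dihydroxydaucan-9-one (C8 epimers) | CC1C[C@H](O)[C@@H]2[C@](C)(CC[C@@]2(O)C(C)C)CC1=O | intermediate
19 | (1R,4R,5S,6S)-6-(tert-butyldimethylsilyloxy)-4-hydroxydaucan-9-one (C8 epimers) | CC1C[C@H](O[Si](C)(C)C(C)(C)C)[C@@H]2[C@](C)(CC[C@@]2(O)C(C)C)CC1=O | intermediate
20 | 4-hydroxybenzoic acid | O=C(O)c1ccc(O)cc1 | starting material
21 | tert-butyldimethylsilyl 4-(tert-butyldimethylsilyloxy)benzoate | CC(C)(C)[Si](C)(C)OC(=O)c1ccc(O[Si](C)(C)C(C)(C)C)cc1 | intermediate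
22 | 4-(tert-butyldimethylsilyloxy)benzoyl chloride | CC(C)(C)[Si](C)(C)Oc1ccc(C(=O)Cl)cc1 | intermediate
23 | lithium (1R,4R,5S,6S)-6-(tert-butyldimethylsilyloxy)-9-oxodaucan-4-olate (C8 epimers; not isolated) | CC1C[C@H](O[Si](C)(C)C(C)(C)C)[C@@H]2[C@](C)(CC[C@@]2(O[Li])C(C)C)CC1=O | intermediate
24 | (1R,4R,5S,6S)-6-(tert-butyldimethylsilyloxy)-9-oxodaucan-4-yl 4-(tert-butyldimethylsilyloxy)benzoate (C8 epimers) | CC1C[C@H](O[Si](C)(C)C(C)(C)C)[C@@H]2[C@](C)(CC[C@@]2(OC(=O)c3ccc(O[Si](C)(C)C(C)(C)C)cc3)C(C)C)CC1=O | intermediate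
25 | (1R,4R,5S,6S)-6-(tert-butyldimethylsilyloxy)-9-oxodauc-7-en-4-yl 4-(tert-butyldimethylsilyloxy)benzoate | CC1=C[C@H](O[Si](C)(C)C(C)(C)C)[C@@H]2[C@](C)(CC[C@@]2(OC(=O)c3ccc(O[Si](C)(C)C(C)(C)C)cc3)C(C)C)CC1=O | intermediate
26 | (1R,4R,5S,6S)-6-hydroxy-9-oxodauc-7-en-4-yl 4-hydroxybenzoate (CNP0153637.1) | CC1=C[C@H](O)[C@@H]2[C@](C)(CC[C@@]2(OC(=O)c2ccc(O)cc2)C(C)C)CC1=O | target

**Step count and risks**

Total step count: 16. Longest linear sequence: 14 (steps 1–11 and 14–16; steps 12 and 13 prepare the acyl chloride).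

Steps most likely to fail:

Step 8. Hydrogen transfer from the stannane to the acyl radical, loss of CO, or 6-exo attack at C7 may outrun the slow 7-endo closure. The fallback sets out from 15 and returns at 16. Selenoester 15 is reduced on purpose with concentrated Bu3SnH and AIBN (the pathway that competes in step 8) to 2-[(1R,2R,3R)-2-[(E)-but-2-enoyl]-1-methyl-3-(propan-2-yl)-3-(triethylsilyloxy)cyclopentyl]acetaldehyde F1. SmI2 with HMPA and t-BuOH in THF then joins C9 to C8 by reductive aldehyde–enone (ketyl–olefin) coupling, which should give (1R,4R,5R)-9-hydroxy-4-(triethylsilyloxy)daucan-6-one F2 as a mixture at C8 and C9. Dess–Martin oxidation of the C9 carbinol leads back to dione 16.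

Step 14. Enolisation of the C9 ketone, 1,3 O-to-O silyl migration from C6 to the C4 alkoxide, or incomplete acylation of the very hindered alkoxide may erode the esterification. The fallback sets out from 19 and returns at 24 without any alkoxide. Silyl ester 21 and acyl chloride 22 are combined to 4-(tert-butyldimethylsilyloxy)benzoic anhydride F3. Lewis-acid catalysis with Bi(OTf)3 in CH2Cl2/MeCN at 0 to 23 °C, a known acylation of tertiary alcohols by aromatic anhydrides, then transfers the aroyl group to the C4 hydroxyl of 19 to give 24.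

Step 2. The aluminium enolate may add sluggishly to the enal, or the aldehyde may discriminate poorly between the two faces at C5 (methyl versus acetate arm); insufficient enantioselection at C1 would also show here. The fallback sets out from 5 and returns at 8. The conjugate addition is run as before, but the enolate is trapped with Me3SiOTf to give tert-butyl 2-[(1R)-1-methyl-3-(trimethylsilyloxy)cyclopent-2-en-1-yl]acetate F4, which can be purified and assayed. A Mukaiyama aldol addition of F4 to 6 with BF3·OEt2 in CH2Cl2 at −78 °C then goes through an open transition state in which the complexed aldehyde approaches anti to the acetate arm, and gives 8 after work-up.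

Further compounds
F1 | step 8 | 2-[(1R,2R,3R)-2-[(E)-but-2-enoyl]-1-methyl-3-(propan-2-yl)-3-(triethylsilyloxy)cyclopentyl]acetaldehyde | C/C=C/C(=O)[C@@H]1[C@@](C)(CC=O)CC[C@@]1(O[Si](CC)(CC)CC)C(C)C
F2 | step 8 | (1R,4R,5R)-9-hydroxy-4-(triethylsilyloxy)daucan-6-one (C8 and C9 epimers) | CC1CC(=O)[C@@H]2[C@](C)(CC[C@@]2(O[Si](CC)(CC)CC)C(C)C)CC1O
F3 | step 14 | 4-(tert-butyldimethylsilyloxy)benzoic anhydride | CC(C)(C)[Si](C)(C)Oc1ccc(cc1)C(=O)OC(=O)c1ccc(O[Si](C)(C)C(C)(C)C)cc1
F4 | step 2 | tert-butyl 2-[(1R)-1-methyl-3-(trimethylsilyloxy)cyclopent-2-en-1-yl]acetate | C[Si](C)(C)OC1=C[C@@](C)(CC(=O)OC(C)(C)C)CC1
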